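**Retrosynthetic overview**

1. Ring atoms are numbered C1–C18 as they appear in the target SMILES: rings A (C2–C6), B (C1, C2, C6–C10, C18), C (C10, C11, C12, C16, C17, C18), D (C12–C16). The route rests on the C/D hydrindane with quaternary C12 and isopropyl-bearing C15. Rings C and D are cut together by a cobalt-mediated alkyne–alkene–CO [2+2+1] (bonds C12–C16, C13–C14, C14–C15) to a 1,7-enyne on the 5-8 bicycle: methallyl on C10, 4-methylpent-2-ynyl on C18.
2. After the cycloaddition the C14 enone is taken to the target by reduction to the 14α-alcohol, hydroxyl-directed α-face hydrogenation of C15=C16, radical deoxygenation and desilylation.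
3. The two enyne arms come from the bicyclic C18 enone: kinetic α′-methallylation at C10, then methylide epoxidation of C18 and opening with isopropylacetylide.
4. Ring B is closed by ring-closing metathesis at C7=C8 on the adduct of a Z-alkenyl metal (C1, C18, C10, C9, C8) with a ring-A vinyl ketone; hydrogenation and 1,3-oxidative transposition give the enone with the ring-locked C1=C2 alkene.
5. Ring order: A from (R)-pulegone (C5, C6), then B (C9 from an auxiliary-controlled conjugate addition), then C and D in one step.

Key step: step 19

Remark: β is the face of the C12 methyl group and α the face of the C18 oxygen; the C18 oxygen is carried as a triethylsilyl ether because this ether is expected to hold through the iridium hydrogenation and the steps after it.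

**Route**

Step 1
Reactants: 1 (R)-(+)-pulegone
Product: 3 methyl trans-pulegenate, via pulegone dibromide 2 (not isolated)
Conditions: Br2, AcOH, 0 °C; then NaOMe, MeOH, reflux
Reagents that add atoms: sodium methoxide, C[O-].[Na+]
Why: Favorskii ring contraction of the dibromo ketone (cyclopropanone from the C6 enolate, opening by methoxide with loss of the second bromide) gives the cyclopentane ester with the isopropylidene group restored, the C5 methyl centre of pulegone is not touched, and methoxide should equilibrate the ester-bearing C6 to the trans isomer.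

Step 2
Reactants: 3 methyl trans-pulegenate
Product: 4 [(1S,5R)-5-methyl-2-(propan-2-ylidene)cyclopentyl]methanol
Conditions: LiAlH4, Et2O, 0 °C
Reagents that add atoms: none
Why: Hydride reduction of the ester to the primary alcohol leaves the tetrasubstituted alkene and both stereocentres unchanged.

Step 3
Reactants: 4 [(1S,5R)-5-methyl-2-(propan-2-ylidene)cyclopentyl]methanol
Product: 5 (1S,5R)-5-methyl-2-(propan-2-ylidene)cyclopentane-1-carbaldehyde
Conditions: Dess–Martin periodinane, CH2Cl2, 0 °C → rt
Reagents that add atoms: none
Why: Dess–Martin oxidation under non-basic conditions gives the β,γ-unsaturated aldehyde without moving the alkene into conjugation, and C6 is already in its more stable trans arrangement.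

Step 4
Reactants: 5 (1S,5R)-5-methyl-2-(propan-2-ylidene)cyclopentane-1-carbaldehyde
Product: 6 (1R,2S)-2-ethenyl-1-methyl-3-(propan-2-ylidene)cyclopentane
Conditions: Ph3PCH3Br, KHMDS, THF, 0 °C; then 5, −78 → 0 °C
Reagents that add atoms: methylenetriphenylphosphorane (made in the flask from methyltriphenylphosphonium bromide), C=P(c1ccccc1)(c1ccccc1)c1ccccc1
Why: Wittig methylenation at low temperature turns the aldehyde carbon (C7) into the vinyl group faster than the ylide can enolise the aldehyde.

Step 5
Reactants: 6 (1R,2S)-2-ethenyl-1-methyl-3-(propan-2-ylidene)cyclopentane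
Product: 7 (2S,3R)-2-ethenyl-3-methylcyclopentan-1-one
Conditions: O3 (1 equiv, Sudan Red 7B end point), CH2Cl2–MeOH, −78 °C; then Me2S
Reagents that add atoms: ozone, [O-][O+]=O
Why: Chemoselective ozonolysis, in which electrophilic ozone should cleave the tetrasubstituted isopropylidene alkene well before the monosubstituted vinyl group, unmasks the C2 ketone with the trans C5/C6 centres in place.

Step 6
Reactants: 8 (S)-4-benzyloxazolidin-2-one; 9 (E)-but-2-enoic anhydride
Product: 10 (S)-4-benzyl-3-[(E)-but-2-enoyl]oxazolidin-2-one
Conditions: Et3N, LiCl, THF, −20 °C → rt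
Reagents that add atoms: none
Why: N-Acylation of the oxazolidinone with the anhydride under lithium chloride and triethylamine activation gives the N-enoyl imide without touching the auxiliary stereocentre.

Step 7
Reactants: 10 (S)-4-benzyl-3-[(E)-but-2-enoyl]oxazolidin-2-one
Product: 11 (S)-4-benzyl-3-[(R)-3-methylpent-4-enoyl]oxazolidin-2-one
Conditions: vinylMgBr, CuBr·SMe2, THF, −78 → −20 °C
Reagents that add atoms: vinylmagnesium bromide, C=C[Mg]Br
Why: Copper-mediated conjugate addition to the magnesium-chelated s-cis N-enoyl oxazolidinone takes place on the alkene face away from the benzyl group, which sets the future C9 (R in this fragment, the centre that carries the β methyl group in the target).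

Step 8
Reactants: 11 (S)-4-benzyl-3-[(R)-3-methylpent-4-enoyl]oxazolidin-2-one
Product: 12 (R)-3-methylpent-4-en-1-ol
Conditions: LiBH4, H2O (1 equiv), Et2O, 0 °C
Reagents that add atoms: none
Why: Reductive cleavage of the imide with lithium borohydride releases the primary alcohol and the auxiliary without affecting the β stereocentre or the vinyl group.

Step 9
Reactants: 12 (R)-3-methylpent-4-en-1-ol
Product: 13 (R)-3-methylpent-4-enal
Conditions: Dess–Martin periodinane, CH2Cl2, 0 °C (volatile, carried on in solution)
Reagents that add atoms: none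
Why: Dess–Martin oxidation gives the aldehyde, whose stereocentre is β to the carbonyl group and cannot epimerise.

Step 10
Reactants: 13 (R)-3-methylpent-4-enal
Product: 14 (3R,5Z)-6-iodo-3-methylhepta-1,5-diene
Conditions: Ph3PEtI, n-BuLi, THF; I2, −78 °C; NaHMDS, −20 °C; then 13, −78 → −20 °C
Reagents that add atoms: (1-iodoethylidene)triphenylphosphorane (made in the flask from ethyltriphenylphosphonium iodide and iodine), CC(I)=P(c1ccccc1)(c1ccccc1)c1ccccc1
Why: Wittig olefination with the α-iodoethylidene ylide (Stork–Zhao type) should give the trisubstituted alkenyl iodide with iodine cis to the chain, the geometry that later places C2 and C10 cis on the C1=C18 alkene.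

Step 11
Reactants: 14 (3R,5Z)-6-iodo-3-methylhepta-1,5-diene; 7 (2S,3R)-2-ethenyl-3-methylcyclopentan-1-one
Product: 17 (1R,2S,3R)-2-ethenyl-3-methyl-1-[(2Z,5R)-5-methylhepta-2,6-dien-2-yl]cyclopentan-1-ol, via alkenyllithium 15 (not isolated), via alkenylcerium dichloride 16 (not isolated)
Conditions: t-BuLi (2 equiv), Et2O, −78 °C; CeCl3, THF, −78 °C; then 7, −78 °C
Reagents that add atoms: none
Why: Iodine–lithium exchange with retention of alkene geometry and transmetalation to the weakly basic organocerium allow 1,2-addition to the easily enolised vinyl ketone, the nucleophile is expected to enter anti to the C6 vinyl group, and the configuration of the new C2 carbinol is of no consequence because C2 becomes sp2 in step 14.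

Step 12
Reactants: 17 (1R,2S,3R)-2-ethenyl-3-methyl-1-[(2Z,5R)-5-methylhepta-2,6-dien-2-yl]cyclopentan-1-ol
Product: 18 (2Z,6Z)-2,5,9-trimethylbicyclo[6.3.0]undeca-2,6-dien-1-ol (alkenes C1=C18 and C7=C8 in target numbering)
Conditions: Grubbs II (5 mol %), CH2Cl2 (3 mM), 40 °C
Reagents that add atoms: none
Why: Ring-closing metathesis of the two monosubstituted alkenes closes ring B at C7=C8 as a 1,5-cyclooctadiene, the Z-trisubstituted C1=C18 alkene and ring A holding the two vinyl groups close and the trisubstituted alkene being too hindered to take part.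

Step 13
Reactants: 18 (2Z,6Z)-2,5,9-trimethylbicyclo[6.3.0]undeca-2,6-dien-1-ol
Product: 19 (2Z)-2,5,9-trimethylbicyclo[6.3.0]undec-2-en-1-ol
Conditions: H2 (1 atm), RhCl(PPh3)3 (10 mol %), benzene, rt
Reagents that add atoms: none
Why: Homogeneous hydrogenation with Wilkinson's catalyst reduces the cis-disubstituted C7=C8 alkene and leaves the trisubstituted C1=C18 alkene of the tertiary allylic alcohol alone.

Step 14
Reactants: 19 (2Z)-2,5,9-trimethylbicyclo[6.3.0]undec-2-en-1-ol
Product: 20 (1Z,5S,8S,9R)-2,5,9-trimethylbicyclo[6.3.0]undec-1-en-3-one (the 5-8 bicyclic C18 enone)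
Conditions: PCC, 4 Å MS, CH2Cl2, rt
Reagents that add atoms: pyridinium chlorochromate, [O-][Cr](=O)(=O)Cl.c1cc[nH+]cc1
Why: Babler–Dauben oxidative transposition ([3,3] shift of the tertiary allylic chromate ester, then oxidation of the secondary chromate) moves oxygen from C2 to C18 and forms the tetrasubstituted C1=C2 alkene, whose geometry is fixed by the eight-membered ring.

Step 15
Reactants: 20 (1Z,5S,8S,9R)-2,5,9-trimethylbicyclo[6.3.0]undec-1-en-3-one; 21 3-bromo-2-methylprop-1-ene (methallyl bromide)
Product: 23 (1Z,4R,5S,8S,9R)-2,5,9-trimethyl-4-(2-methylprop-2-enyl)bicyclo[6.3.0]undec-1-en-3-one, via lithium enolate 22 (not isolated)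
Conditions: LDA, THF, −78 °C; then 21, DMPU, −78 → −40 °C
Reagents that add atoms: none
Why: Kinetic deprotonation of the enone at the α′ carbon C10 and alkylation of the cross-conjugated enolate with the allylic bromide should occur anti to the C9 methyl group (H9 in the enolate plane to avoid allylic strain, attack from the ring periphery), which sets C10 with the methallyl group α and trans to the methyl group.

Step 16
Reactants: 23 (1Z,4R,5S,8S,9R)-2,5,9-trimethyl-4-(2-methylprop-2-enyl)bicyclo[6.3.0]undec-1-en-3-one
Product: 24 C18 spiro-oxirane of 23 (oxirane CH2 = C17 on the β face; oxygen α)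
Conditions: Me3SI, n-BuLi, THF, −10 °C; then 23, −10 °C → rt
Reagents that add atoms: dimethylsulfonium methylide (made in the flask from trimethylsulfonium iodide), [CH2-][S+](C)C
Why: Corey–Chaykovsky epoxidation, in which the small sulfonium methylide adds 1,2 to the hindered enone carbonyl from the face opposite the C10 methallyl group and then closes the oxirane, sets C18 with C17 β and the oxygen α.

Step 17
Reactants: 24 C18 spiro-oxirane; 25 3-methylbut-1-yne
Product: 27 C18 tertiary alcohol (OH α) with a β 4-methylpent-2-ynyl group and the α methallyl group on C10, via lithium 3-methylbut-1-yn-1-ide 26 (not isolated)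
Conditions: 25, n-BuLi, THF, −78 → 0 °C; then 24, DMSO, rt → 50 °C
Reagents that add atoms: none
Why: SN2 opening of the 2,2-disubstituted oxirane by the lithium acetylide in a dipolar solvent takes place at the methylene carbon C17 (the tertiary allylic carbon C18 is not attacked in the absence of a Lewis acid) and gives the homopropargylic tertiary alcohol with the C18 configuration fixed in step 16.

Step 18
Reactants: 27 C18 tertiary alcohol
Product: 28 triethylsilyl ether of 27 (the 1,7-enyne: C12=C13 alkene, C15≡C16 alkyne)
Conditions: Et3SiOTf, 2,6-lutidine, CH2Cl2, −78 → 0 °C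
Reagents that add atoms: triethylsilyl trifluoromethanesulfonate, CC[Si](CC)(CC)OS(=O)(=O)C(F)(F)F
Why: Silylation of the hindered tertiary alcohol with the silyl triflate gives the triethylsilyl ether, which keeps the oxygen from binding cobalt and later from directing hydrogenation towards C1=C2.

Step 19
Reactants: 28 1,7-enyne triethylsilyl ether; 29 carbon monoxide
Product: 31 tetracyclic C14 enone (C15=C16 with isopropyl on C15; 12-methyl β; OSiEt3 on C18), via alkyne–dicobalt hexacarbonyl complex 30 (not isolated)
Conditions: Co2(CO)8 (1.1 equiv), ClCH2CH2Cl, rt; then n-BuSMe (4 equiv), CO (1 atm), 83 °C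
Reagents that add atoms: none
Why: The alkyne of 28 forms the Co2(CO)6 complex 30, the sulfide opens a coordination site, the C12=C13 alkene binds and inserts into a Co–C16 bond (C12–C16), CO inserts into the Co–C13 bond (C13–C14) and reductive elimination makes C14–C15, which is a Pauson–Khand [2+2+1] cycloaddition. The closest known case is the intramolecular Pauson–Khand reaction of 1,7-enynes that carry a 1,1-disubstituted alkene and give bicyclo[4.3.0]nonenones with an angular methyl group. Ring C (C10, C11, C12, C16, C17, C18) closes as the six-membered tether ring in the alkene-insertion step, and ring D (C12–C16) closes as the cyclopentenone in the CO-insertion and reductive-elimination steps. C12 is the only new stereocentre: ring C should form as a chair whose two bonds into ring B (C10–C9 and C18–C1) are equatorial, and the nearly planar enone ring needs C13 equatorial, so the methyl group ends up axial on the β face, syn to H10. The step needs this alkene-face selectivity and reaction at the methallyl alkene only; the trans arrangement of the two arms on C10 and the fully substituted C18 fold the chain for closure, and the tetrasubstituted C1=C2 alkene is too hindered to bind cobalt and cannot reach the alkyne in an unstrained ring.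

Step 20
Reactants: 31 tetracyclic C14 enone
Product: 32 14α-allylic alcohol (14R; C15=C16 kept; OSiEt3 on C18)
Conditions: (S)-Me-CBS (0.5 equiv), BH3·THF, THF, −20 °C
Reagents that add atoms: none
Why: Corey–Bakshi–Shibata reduction under catalyst control (the substituted alkene arm C15 as the large group, the C13 methylene as the small one) should deliver hydride to the β face of the C14 carbonyl group and give the 14α alcohol, against the modest substrate preference for attack anti to the C12 methyl group.

Step 21
Reactants: 32 14α-allylic alcohol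
Product: 33 saturated 14α-alcohol (H15 α, H16 α, isopropyl β, trans C/D fusion; OSiEt3 on C18)
Conditions: [Ir(cod)(PCy3)(py)]PF6 (20 mol %), H2 (1–50 bar), CH2Cl2, rt
Reagents that add atoms: none
Why: Hydroxyl-directed hydrogenation with Crabtree's catalyst, in which iridium bound to the α C14 hydroxyl group adds both hydrogens to the α face of the tetrasubstituted C15=C16 alkene, sets C15 and C16 in one event, while the C1=C2 alkene has no free hydroxyl group next to it and is more hindered.

Step 22
Reactants: 33 saturated 14α-alcohol
Product: 34 C14 O-(imidazole-1-carbothioate) of 33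
Conditions: 1,1′-thiocarbonyldiimidazole, DMAP, ClCH2CH2Cl, 80 °C
Reagents that add atoms: 1,1′-thiocarbonyldiimidazole, S=C(n1ccnc1)n1ccnc1
Why: Acylation of the secondary C14 alcohol gives the thiocarbonyl derivative needed for the Barton–McCombie deoxygenation without any base that could disturb the neighbouring centres.

Step 23
Reactants: 34 C14 O-(imidazole-1-carbothioate)
Product: 35 triethylsilyl ether of the target
Conditions: Bu3SnH, AIBN, toluene, 110 °C
Reagents that add atoms: none
Why: Barton–McCombie radical deoxygenation replaces the C14 oxygen by hydrogen through a secondary radical that cannot epimerise C15 or C16.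

Step 24
Reactants: 35 triethylsilyl ether of the target
Product: 36 target
Conditions: TBAF, THF, 50 °C
Reagents that add atoms: none
Why: Fluoride cleavage of the triethylsilyl ether under non-acidic conditions frees the tertiary allylic C18 alcohol without ionising it and gives the target.

**Compound list**

1 | (R)-(+)-pulegone, (5R)-5-methyl-2-(propan-2-ylidene)cyclohexan-1-one | C[C@@H]1CCC(=C(C)C)C(=O)C1 | starting material
2 | pulegone dibromide, (5R)-2-bromo-2-(2-bromopropan-2-yl)-5-methylcyclohexan-1-one (C2 epimers) | C[C@@H]1CCC(Br)(C(C)(C)Br)C(=O)C1 | intermediate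
3 | methyl trans-pulegenate, methyl (1S,5R)-5-methyl-2-(propan-2-ylidene)cyclopentane-1-carboxylate | CC(C)=C1CC[C@@H](C)[C@@H]1C(=O)OC | intermediate
4 | [(1S,5R)-5-methyl-2-(propan-2-ylidene)cyclopentyl]methanol | CC(C)=C1CC[C@@H](C)[C@@H]1CO | intermediate
5 | (1S,5R)-5-methyl-2-(propan-2-ylidene)cyclopentane-1-carbaldehyde | CC(C)=C1CC[C@@H](C)[C@@H]1C=O | intermediate
6 | (1R,2S)-2-ethenyl-1-methyl-3-(propan-2-ylidene)cyclopentane (trans) | CC(C)=C1CC[C@@H](C)[C@@H]1C=C | intermediate
7 | (2S,3R)-2-ethenyl-3-methylcyclopentan-1-one (trans; ring A with C2 ketone, C6 vinyl, C5 methyl) | O=C1CC[C@@H](C)[C@@H]1C=C | intermediate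
8 | (S)-4-benzyloxazolidin-2-one | O=C1N[C@@H](Cc2ccccc2)CO1 | starting material
9 | (E)-but-2-enoic anhydride (crotonic anhydride) | C/C=C/C(=O)OC(=O)/C=C/C | starting material
10 | (S)-4-benzyl-3-[(E)-but-2-enoyl]oxazolidin-2-one | C/C=C/C(=O)N1[C@@H](Cc2ccccc2)COC1=O | intermediate
11 | (S)-4-benzyl-3-[(R)-3-methylpent-4-enoyl]oxazolidin-2-one | C=C[C@H](C)CC(=O)N1[C@@H](Cc2ccccc2)COC1=O | intermediate
12 | (R)-3-methylpent-4-en-1-ol | C=C[C@H](C)CCO | intermediate
13 | (R)-3-methylpent-4-enal | C=C[C@H](C)CC=O | intermediate
14 | (3R,5Z)-6-iodo-3-methylhepta-1,5-diene | C=C[C@H](C)C/C=C(/C)I | intermediate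
15 | alkenyllithium from 14 (lithium in place of iodine, alkene geometry kept) | C=C[C@H](C)C/C=C(/C)[Li] | intermediate
16 | alkenylcerium dichloride from 15 (same geometry) | C=C[C@H](C)C/C=C(/C)[Ce](Cl)Cl | intermediate
17 | (1R,2S,3R)-2-ethenyl-3-methyl-1-[(2Z,5R)-5-methylhepta-2,6-dien-2-yl]cyclopentan-1-ol (OH cis to the vinyl group) | C=C[C@H](C)C/C=C(/C)[C@@]1(O)CC[C@@H](C)[C@@H]1C=C | intermediate
18 | (2Z,6Z)-2,5,9-trimethylbicyclo[6.3.0]undeca-2,6-dien-1-ol; target numbering: OH on C2 (β), H6 α, 5-methyl α, 9-methyl β, alkenes C1=C18 and C7=C8 | C/C1=C/C[C@@H](C)/C=C\[C@H]2[C@H](C)CC[C@]12O | intermediate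
19 | (2Z)-2,5,9-trimethylbicyclo[6.3.0]undec-2-en-1-ol (18 with C7–C8 saturated) | C/C1=C/C[C@@H](C)CC[C@H]2[C@H](C)CC[C@]12O | intermediate
20 | (1Z,5S,8S,9R)-2,5,9-trimethylbicyclo[6.3.0]undec-1-en-3-one; C18 ketone, C1=C2 alkene, 5-methyl α, H6 α, 9-methyl β | C/C1=C2\CC[C@@H](C)[C@@H]2CC[C@H](C)CC1=O | intermediate
21 | 3-bromo-2-methylprop-1-ene (methallyl bromide) | C=C(C)CBr | starting material
22 | lithium C10=C18 enolate of 20 (ring Z) | [Li]O/C1=C/[C@@H](C)CC[C@H]2[C@H](C)CC\C2=C1/C | intermediate
23 | (1Z,4R,5S,8S,9R)-2,5,9-trimethyl-4-(2-methylprop-2-enyl)bicyclo[6.3.0]undec-1-en-3-one; methallyl on C10 α, trans to the 9-methyl | C/C1=C2\CC[C@@H](C)[C@@H]2CC[C@H](C)[C@@H](CC(C)=C)C1=O | intermediate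
24 | C18 spiro-oxirane of 23; oxirane CH2 (C17) β, oxygen α | C/C1=C2\CC[C@@H](C)[C@@H]2CC[C@H](C)[C@@H](CC(C)=C)[C@]13CO3 | intermediate
25 | 3-methylbut-1-yne | CC(C)C#C | starting material
26 | lithium 3-methylbut-1-yn-1-ide | CC(C)C#C[Li] | intermediate
27 | 5-8 bicyclic C18 tertiary alcohol: OH α, 4-methylpent-2-ynyl on C18 β, methallyl on C10 α | C/C1=C2\CC[C@@H](C)[C@@H]2CC[C@H](C)[C@@H](CC(C)=C)[C@]1(O)CC#CC(C)C | intermediate
28 | triethylsilyl ether of 27 (1,7-enyne) | C/C1=C2\CC[C@@H](C)[C@@H]2CC[C@H](C)[C@@H](CC(C)=C)[C@]1(O[Si](CC)(CC)CC)CC#CC(C)C | intermediate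
29 | carbon monoxide | [C-]#[O+] | starting material
30 | hexacarbonyldicobalt complex of the C15≡C16 alkyne of 28 | C/C1=C2\CC[C@@H](C)[C@@H]2CC[C@H](C)[C@@H](CC(C)=C)[C@]1(O[Si](CC)(CC)CC)CC12[Co]3(=C=O)(=C=O)(=C=O)[Co]1(=C=O)(=C=O)(=C=O)C23C(C)C | intermediate
31 | tetracyclic enone: C14 ketone, C15=C16 alkene, isopropyl on C15, 12-methyl β, H10 β, OSiEt3 on C18 α | C/C1=C2\CC[C@@H](C)[C@@H]2CC[C@H](C)[C@H]2C[C@@]3(C)CC(=O)C(C(C)C)=C3C[C@]12O[Si](CC)(CC)CC | intermediate
32 | 14α-allylic alcohol (14R) of 31 | C/C1=C2\CC[C@@H](C)[C@@H]2CC[C@H](C)[C@H]2C[C@@]3(C)C[C@@H](O)C(C(C)C)=C3C[C@]12O[Si](CC)(CC)CC | intermediate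
33 | saturated 14α-alcohol: H15 α, H16 α, isopropyl β, OSiEt3 on C18 | C/C1=C2\CC[C@@H](C)[C@@H]2CC[C@H](C)[C@H]2C[C@@]3(C)C[C@@H](O)[C@H](C(C)C)[C@@H]3C[C@]12O[Si](CC)(CC)CC | intermediate
34 | C14 O-(imidazole-1-carbothioate) of 33 | C/C1=C2\CC[C@@H](C)[C@@H]2CC[C@H](C)[C@H]2C[C@@]3(C)C[C@@H](OC(=S)n4ccnc4)[C@H](C(C)C)[C@@H]3C[C@]12O[Si](CC)(CC)CC | intermediate
35 | triethylsilyl ether of the target | C/C1=C2\CC[C@@H](C)[C@@H]2CC[C@H](C)[C@H]2C[C@@]3(C)CC[C@H](C(C)C)[C@@H]3C[C@]12O[Si](CC)(CC)CC | intermediate
36 | target | C/C1=C2\CC[C@@H](C)[C@@H]2CC[C@H](C)[C@H]2C[C@@]3(C)CC[C@H](C(C)C)[C@@H]3C[C@]12O | target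

**Step count**

Total: 24 steps. Longest linear sequence: 19 steps (steps 1–5, then 11–24; the branch through steps 6–10, then 11–24, is equally long).

**Steps most likely to fail**

Step 19 (Pauson–Khand cycloaddition). Alkene insertion may be too slow for a 1,7-enyne that combines a 1,1-disubstituted alkene with an isopropyl-substituted alkyne. Decomplexation, reduction of the complexed alkyne or closure through the other alkene face (the C12 epimer) could then compete. The fallback sets out from 28 and uses a group-4 metallacycle in place of the cobalt complex. Treatment of 28 with Cp2Ti(PMe3)2 in toluene at room temperature should couple the alkyne and the alkene reductively on titanium(II) to give the titanacyclopentene F1, with the same chair-like folding of ring C. Exposure of F1 to CO (1–2 atm, 60–90 °C) inserts CO into the Ti–C13 bond, and reductive elimination gives enone 31, where the route is rejoined. Titanocene-mediated cyclisation and carbonylation of enynes is known for 1,6- and 1,7-enynes, including those with 1,1-disubstituted alkenes.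

Step 21 (directed hydrogenation). The catalyst may fail to turn over at the hindered tetrasubstituted C15=C16 alkene because the axial C18 silyl ether crowds the α face. Slow saturation of C1=C2 or loss of the silyl ether could also occur.

Step 17 (epoxide opening). Substitution at the hindered methylene of the spiro-oxirane may be sluggish, so that base-induced isomerisation of the allylic epoxide to a dienol or reaction at the wrong carbon takes over. The fallback sets out from ketone 23 and bypasses the epoxide. Allenylmagnesium bromide (from propargyl bromide and Mg with catalytic HgCl2, Et2O, −78 °C) should add to the C18 carbonyl group anti to the methallyl group and give the terminal homopropargylic alcohol F2. NBS with catalytic AgNO3 in acetone converts F2 into the bromoalkyne F3. Copper-catalysed coupling of F3 with isopropylmagnesium chloride (2.2 equiv, CuCl2 cat., NMP, THF, 0 °C; the first equivalent is used by the hydroxyl group) then gives 27, where the route is rejoined.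

**Further compounds**

F1 | step 19 | titanacyclopentene from 28: Cp2Ti bonded to C13 and C15, C12–C16 bond formed | C/C1=C2\CC[C@@H](C)[C@@H]2CC[C@H](C)[C@H]2C[C@@]3(C)C[Ti](C4C=CC=C4)(C4C=CC=C4)C(C(C)C)=C3C[C@]12O[Si](CC)(CC)CC
F2 | step 17 | C18 tertiary alcohol (OH α) with a β prop-2-ynyl group and the α methallyl group on C10 | C/C1=C2\CC[C@@H](C)[C@@H]2CC[C@H](C)[C@@H](CC(C)=C)[C@]1(O)CC#C
F3 | step 17 | 3-bromoprop-2-ynyl analogue of F2 | C/C1=C2\CC[C@@H](C)[C@@H]2CC[C@H](C)[C@@H](CC(C)=C)[C@]1(O)CC#CBr
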